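**Remark on the chemistry:** the target has no stereogenic element, so only constitution has to be controlled. The structures of 6, 9 and 12 were checked atom by atom against the target and needed no correction. "Not isolated" means carried on crude after a simple work-up.

## Structural features

The target 13 is a linear tridepside of three benzene rings, each a 2-oxygenated 6-methylbenzoyl unit of the orsellinic acid family. Ring A (2-hydroxy-4-methoxy-6-methylbenzoyl) is bound as an aryl ester to the C4 oxygen of ring B (2-hydroxy-6-methylbenzoyl). The carbonyl of ring B is bound in the same way to the C4 oxygen of ring C, a methyl 2-methoxy-6-methylbenzoate. There is no stereocentre and no stereoisomerism. The fragile parts are the two depside esters, which transacylate under base or in hot alcohols once the ortho phenols are free, and the salicylic-type acids behind them, which can lose CO2 in hot acid. The difficulty is twofold: every carbonyl carbon lies between two ortho substituents, so acyl transfer is slow, and the five phenolic oxygens must end as two chelated phenols, two methyl ethers and two aryl esters. The key step uses the hydrogen pattern of ring B in depside 6. C4–H is the only aromatic C–H with hydrogen on both neighbours (C3 and C5), whereas C3–H and C5–H of ring B and C3–H and C5–H of ring C each have an ortho substituent. A sterically governed borylation can therefore place boron, and then the carboxylate oxygen of ring A, on that carbon alone.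

## Logic of the disconnections

**13 to 12.** The two O–CH2 acetal bonds on the C2 oxygens of rings A and B are the last to be cleaved. Masking is needed because free chelated phenols would bind copper and compete as oxygen nucleophiles in the coupling. The skeleton is not simplified, but the end-game then carries only inert ethers. The demand is an unmasking that leaves two aryl esters alone, so aqueous acid without any alcohol.

**12 to 6 and 9 (through 11 and 10).** The bond cut is the one between C4 of ring B and the ester oxygen of ring A, an aryl C–O bond and not the usual acyl C–O bond. The carbonyl carbon of ring A is shielded on both sides, while its carboxylate oxygen is exposed. In addition, ring B then needs no oxygen at C4 at the outset, so it can come from a ring with one oxygen and not two that would have to be told apart. A three-ring ester becomes a two-ring depside and a one-ring acid. The forward step must functionalise one of five aromatic C–H bonds of 6 and must tolerate two acetals and three esters. As an improvement, the pinacol boronate 10 is not coupled directly; the pinacol is stripped so that the copper step runs on the free boronic acid 11, and pyridine buffers the copper salt.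

**6 to 5.** The O–CH3 bond on the C2 oxygen of ring C is cut. Leaving this methyl group until after the esterification lets ring C enter as an unprotected diol, which saves a protection and deprotection sequence. It also ensures that 6 has no acidic hydrogen when it meets the iridium catalyst. The demand is an alkylation under base that does not cleave the aryl ester already in place.

**5 to 3 and 4.** The acyl C–O bond between the ring B carbonyl and the C4 oxygen of ring C is cut. Here the classical cut is acceptable, because the two hydroxyls of 4 are differentiated by the hydrogen bond of the C2 hydroxyl to the methyl ester. Two monocyclic pieces result. The forward step needs non-acidic activation of a di-ortho-substituted acid and selectivity for the C4 hydroxyl.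

**3 to 1 (through 2).** The O–CH2 acetal bond on the C2 oxygen is cut. Compound 1 is sold with exactly one ring oxygen, which is what makes C4 a plain C–H. Both acidic groups are alkylated in the forward direction, so the ester-type acetal of 2 must be split again by base while the ether-type acetal stays.

**9 to 8 to 7 to 4.** Three bonds are cut in turn: the carboxyl O–CH3 bond, the O–CH2 acetal bond on the C2 oxygen, and the O–CH3 bond on the C4 oxygen. Compound 4 thus serves as the source of both ring A and ring C. The demands are mono-methylation at the non-chelated hydroxyl, and a forcing saponification of a shielded ester under conditions the acetal survives.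

## Other disconnections considered

**Alternative 1:** The cut runs through ring C itself. Its C1–C6, C1–C2, C3–C4 and C4–C5 bonds are disconnected, leading from the ring C phenol A3 (methyl 4-hydroxy-2-methoxy-6-methylbenzoate) to the diazo keto ester A1 (methyl 2-diazo-4-methyl-3-oxopent-4-enoate) and methoxyacetylene A2.

- Forward step: irradiation of A1 would trigger a Wolff rearrangement in which the isopropenyl group migrates (C1–C6). The resulting vinylketene would add to A2 by (2+2) cycloaddition (C1–C2 and C3–C4). Four-electron ring opening, six-electron ring closure (C4–C5) and tautomerisation would then give A3.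
- In favour: the oxygens are differentiated by construction, the methoxy group coming from the alkyne and the free hydroxyl from the ketene carbonyl. A3 could be esterified directly with 3 to give 6, so no depside would see K2CO3. On this point it is better than steps 2 and 3 of the chosen plan.
- Against: A2 is volatile, polymerises easily and must be made fresh. A1 requires diazo transfer onto a sensitive enone keto ester. The Wolff step has two possible migrating groups. The ester-substituted ketene could add to the electron-rich alkyne as a heterodiene instead of by (2+2). Photolysis of a diazo compound is awkward on scale.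
- Comparison: structurally it solves only the oxygen pattern of ring C and leaves the C4 oxygen of ring B and the hindered ring A ester untouched. Mechanistically, a four-stage pericyclic cascade does what one hydrogen bond in 4 already does in the chosen plan. In step count, about four operations plus the esterification would replace the two steps from 4 to 6. Both plans are equal in needing no protecting group on ring C.

**Alternative 2:** Ring B is opened to a polyketide chain. The bond from the ring B carbonyl to the ring C oxygen and the C1–C6 bond of ring B are cut, leading to the diketo-dioxinone A4 (2,2-dimethyl-6-(2,4-dioxopentyl)-4H-1,3-dioxin-4-one) and A3.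

- Forward step: heating A4 with A3 would release an acylketene by retro-(4+2) reaction, which the phenol captures to give the aryl triketo ester A5 (methyl 2-methoxy-6-methyl-4-(3,5,7-trioxooctanoyloxy)benzoate). Cs2CO3 and then acid would close ring B by aldol condensation and dehydration to the ring B-C diol A6 (methyl 4-(2,4-dihydroxy-6-methylbenzoyloxy)-2-methoxy-6-methylbenzoate).
- In favour: the hindered B-C ester is made by addition to a ketene, so no di-ortho-substituted acid is activated. This is better than the carbodiimide activation of 3 in step 2. Ring B needs no protecting group and no precious metal, which is also better.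
- Against: the aryl ester of A5 has a good leaving group, and under Cs2CO3 an enolate oxygen could expel the phenoxide and form a pyrone. A4 takes about three steps and is sensitive. A3 takes three steps from 4. After A6, ring A must still be attached by activating the hindered acid 9, and the C4 and C2 hydroxyls of ring B must be told apart.
- Comparison: structurally it leaves two phenols on ring B to differentiate, which the chosen plan avoids by starting from a ring with one oxygen. Mechanistically it builds the arene by C–C bond formation, where the chosen plan functionalises a C–H bond of a finished arene. In step count it comes to roughly twelve steps against eight.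

**Alternative 3:** The ring A ester is cut on both sides of its carbonyl: the C1(ring A)–carbonyl bond and the carbonyl–O(ring B) bond. The three components are the aryl iodide A7 (1-(benzyloxy)-2-iodo-5-methoxy-3-methylbenzene), carbon monoxide A8 and the diol A6.

- Forward step: with Pd(OAc)2 and Xantphos, zerovalent palladium would insert into the C–I bond, A8 would insert to give an aroyl divalent palladium species, and the C4 phenoxide of A6 would capture it. The product is the O-benzyl ether A9 of the target, and hydrogenolysis would then give 13.
- In favour: like the chosen plan, it never activates a preformed hindered ring A acid, so the two are equal on this point. The end-game has one protecting group, and its removal by hydrogenolysis is neutral. That is gentler on the depsides than the acid of step 8, so better on this point.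
- Against: a di-ortho-substituted aroyl palladium species is captured slowly by a weakly nucleophilic phenol. The base and heat of an aryloxycarbonylation endanger the B-C ester of A6, whose ortho phenol is free. The two phenols of A6 must be distinguished. A7 requires iodination at one of three activated positions of an orcinol diether. A toxic gas is used.
- Comparison: structurally it depends on A6 and so inherits the length of alternative 2. Mechanistically it joins three components at palladium, where the chosen plan uses a two-stage C–H to C–O conversion. In step count it comes to eleven or more against eight.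

Key step: step 7

## Route

Step 1
Reactants: 1 2-hydroxy-6-methylbenzoic acid (6-methylsalicylic acid)
Product: 3 2-(methoxymethoxy)-6-methylbenzoic acid, via methoxymethyl 2-(methoxymethoxy)-6-methylbenzoate 2 (not isolated)
Conditions: NaH (2.2 equiv), MOMCl (2.3 equiv), THF/DMF, 0 °C to rt; then 2 M NaOH, MeOH, 50 °C; 1 M HCl to pH 4 at 0 °C
Reagents that add atoms: chloromethyl methyl ether, COCCl; sodium hydroxide, [Na+].[OH-] (one carboxyl oxygen, by acyl–oxygen cleavage)
Why: Williamson-type O-alkylation of the carboxylate and of the NaH-generated phenoxide by the reactive alpha-chloro ether should give 2; saponification then removes only the ester-type acetal, since its hemiacetal alkoxide is a good leaving group and the aryl acetal ether is inert to base. Cold acidification to pH 4 keeps the remaining acetal intact.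

Step 2
Reactants: 3 2-(methoxymethoxy)-6-methylbenzoic acid; 4 methyl 2,4-dihydroxy-6-methylbenzoate (methyl orsellinate)
Product: 5 methyl 2-hydroxy-4-[2-(methoxymethoxy)-6-methylbenzoyloxy]-6-methylbenzoate
Conditions: DCC (1.2 equiv), DMAP (0.2 equiv), CH2Cl2, 0 °C to rt
Reagents that add atoms: none
Why: Steglich esterification, in which DMAP turns the O-acylisourea into an acylpyridinium ion that the free and more acidic C4 phenol of 4 should attack. The C2 phenol is hydrogen-bonded to the methyl ester and flanked by it, so mono-acylation at C4 is expected, and the neutral medium spares the acetal.

Step 3
Reactants: 5 methyl 2-hydroxy-4-[2-(methoxymethoxy)-6-methylbenzoyloxy]-6-methylbenzoate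
Product: 6 methyl 2-methoxy-4-[2-(methoxymethoxy)-6-methylbenzoyloxy]-6-methylbenzoate
Conditions: MeI (3 equiv), K2CO3 (2 equiv), DMF, rt to 40 °C
Reagents that add atoms: iodomethane, CI
Why: Williamson ether synthesis (SN2) on the chelated phenoxide, which K2CO3 in DMF should generate. The aryl ester carbonyl is shielded by its two ortho substituents and should resist attack by phenoxide or carbonate at this temperature.

Step 4
Reactants: 4 methyl 2,4-dihydroxy-6-methylbenzoate (methyl orsellinate)
Product: 7 methyl 2-hydroxy-4-methoxy-6-methylbenzoate
Conditions: MeI (1.1 equiv), K2CO3 (1.1 equiv), acetone, rt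
Reagents that add atoms: iodomethane, CI
Why: Selective Williamson methylation; the C4 hydroxyl is the more acidic and is not hydrogen-bonded, so with one equivalent of base and iodomethane it should react alone while the chelated C2 hydroxyl stays free.

Step 5
Reactants: 7 methyl 2-hydroxy-4-methoxy-6-methylbenzoate
Product: 8 methyl 4-methoxy-2-(methoxymethoxy)-6-methylbenzoate
Conditions: NaH (1.3 equiv), MOMCl (1.3 equiv), THF/DMF, 0 °C to rt
Reagents that add atoms: chloromethyl methyl ether, COCCl
Why: Williamson-type acetal formation; NaH breaks the intramolecular hydrogen bond by irreversible deprotonation, and the phenoxide should be alkylated quickly by the alpha-chloro ether.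

Step 6
Reactants: 8 methyl 4-methoxy-2-(methoxymethoxy)-6-methylbenzoate
Product: 9 4-methoxy-2-(methoxymethoxy)-6-methylbenzoic acid
Conditions: KOH (5 equiv), DMSO/H2O, 90 °C; then 1 M HCl to pH 4 at 0 °C
Reagents that add atoms: potassium hydroxide, [K+].[OH-] (one carboxyl oxygen)
Why: Saponification of a hindered ester, forced by poorly solvated hydroxide in aqueous DMSO; the methyl ether and the acetal are stable to base. Cold, mild acidification should avoid both acetal loss and decarboxylation.

Step 7
Reactants: 6 methyl 2-methoxy-4-[2-(methoxymethoxy)-6-methylbenzoyloxy]-6-methylbenzoate; 9 4-methoxy-2-(methoxymethoxy)-6-methylbenzoic acid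
Product: 12 methyl 2-methoxy-4-{4-[4-methoxy-2-(methoxymethoxy)-6-methylbenzoyloxy]-2-(methoxymethoxy)-6-methylbenzoyloxy}-6-methylbenzoate (bis-MOM ether of the target), via ring B C4 pinacol boronate 10 (not isolated), via ring B C4 boronic acid 11 (not isolated)
Conditions: [Ir(OMe)(cod)]2 (2 mol %), dtbpy (4 mol %), B2pin2 (1.0 equiv), THF, 80 °C; evaporate; NaIO4, NH4OAc, acetone/H2O, rt; extract; 9 (2 equiv), Cu(OTf)2 (40 mol %), pyridine, 4 Å MS, EtOAc, air, 60 °C
Reagents that add atoms: none
Why: The precatalyst, the bipyridine and B2pin2 form a trivalent iridium tris(boryl) complex that cleaves an aromatic C–H bond and releases the aryl boronate by C–B reductive elimination; being bulky, it reacts only where both ortho positions carry hydrogen. In 6 this holds for C4–H of ring B alone (C3–H is next to the methoxymethoxy group, C5–H next to the methyl group, both ring C hydrogens lie between two substituents) and the acetal has no aromatic C–H of its own, so 10 should form as one isomer; the closest known reaction type is the borylation of 1,2,3-trisubstituted arenes at C5. Periodate then removes the pinacol as acetone under NH4OAc buffering and gives the free boronic acid 11, the boron species for which copper-mediated O-arylation of carboxylic acids (Chan–Lam coupling) is established. In that coupling the aryl group passes from boron to a divalent copper carboxylate of 9, oxidation gives an aryl trivalent copper carboxylate, and C–O reductive elimination gives the aryl ester and monovalent copper, which air returns to divalent copper. The new bond is C4(ring B)–O, so the shielded carbonyl carbon of ring A is never attacked and its hindrance does not matter. Triflate is a counter-ion that cannot compete as an oxygen nucleophile, pyridine keeps the medium from becoming acidic enough to touch the two acetals, and 9 is used in excess because the boron partner is the more valuable one. No ring is closed and no stereocentre is created.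

Step 8
Reactants: 12 methyl 2-methoxy-4-{4-[4-methoxy-2-(methoxymethoxy)-6-methylbenzoyloxy]-2-(methoxymethoxy)-6-methylbenzoyloxy}-6-methylbenzoate
Product: 13 methyl 4-{2-hydroxy-4-[(2-hydroxy-4-methoxy-6-methylbenzoyl)oxy]-6-methylbenzoyloxy}-2-methoxy-6-methylbenzoate (target)
Conditions: 3 M aq. HCl, THF, rt to 40 °C
Reagents that add atoms: none
Why: Acid-catalysed acetal hydrolysis through the methoxymethyl oxocarbenium ion, with each phenol oxygen retained; acetals ortho to a carbonyl leave readily because the emerging phenol is stabilised by chelation. Water in THF with no alcohol present should prevent transesterification of the two hindered aryl esters.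

## Compound list

1 | 2-hydroxy-6-methylbenzoic acid (6-methylsalicylic acid) | Cc1cccc(O)c1C(=O)O | starting material
2 | methoxymethyl 2-(methoxymethoxy)-6-methylbenzoate | COCOC(=O)c1c(C)cccc1OCOC | intermediate
3 | 2-(methoxymethoxy)-6-methylbenzoic acid | COCOc1cccc(C)c1C(=O)O | intermediate
4 | methyl 2,4-dihydroxy-6-methylbenzoate (methyl orsellinate) | COC(=O)c1c(C)cc(O)cc1O | starting material
5 | methyl 2-hydroxy-4-[2-(methoxymethoxy)-6-methylbenzoyloxy]-6-methylbenzoate | COCOc1cccc(C)c1C(=O)Oc1cc(C)c(C(=O)OC)c(O)c1 | intermediate
6 | methyl 2-methoxy-4-[2-(methoxymethoxy)-6-methylbenzoyloxy]-6-methylbenzoate | COCOc1cccc(C)c1C(=O)Oc1cc(C)c(C(=O)OC)c(OC)c1 | intermediate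
7 | methyl 2-hydroxy-4-methoxy-6-methylbenzoate | COC(=O)c1c(C)cc(OC)cc1O | intermediate
8 | methyl 4-methoxy-2-(methoxymethoxy)-6-methylbenzoate | COCOc1cc(OC)cc(C)c1C(=O)OC | intermediate
9 | 4-methoxy-2-(methoxymethoxy)-6-methylbenzoic acid | COCOc1cc(OC)cc(C)c1C(=O)O | intermediate
10 | methyl 2-methoxy-4-[2-(methoxymethoxy)-6-methyl-4-(4,4,5,5-tetramethyl-1,3,2-dioxaborolan-2-yl)benzoyloxy]-6-methylbenzoate | COCOc1cc(B2OC(C)(C)C(C)(C)O2)cc(C)c1C(=O)Oc1cc(C)c(C(=O)OC)c(OC)c1 | intermediate
11 | [4-{[3-methoxy-4-(methoxycarbonyl)-5-methylphenoxy]carbonyl}-3-(methoxymethoxy)-5-methylphenyl]boronic acid | COCOc1cc(B(O)O)cc(C)c1C(=O)Oc1cc(C)c(C(=O)OC)c(OC)c1 | intermediate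
12 | methyl 2-methoxy-4-{4-[4-methoxy-2-(methoxymethoxy)-6-methylbenzoyloxy]-2-(methoxymethoxy)-6-methylbenzoyloxy}-6-methylbenzoate | COC(=O)c1c(C)cc(OC(=O)c2c(C)cc(OC(=O)c3c(C)cc(OC)cc3OCOC)cc2OCOC)cc1OC | intermediate
13 | methyl 4-{2-hydroxy-4-[(2-hydroxy-4-methoxy-6-methylbenzoyl)oxy]-6-methylbenzoyloxy}-2-methoxy-6-methylbenzoate | COC(=O)c1c(C)cc(OC(=O)c2c(C)cc(OC(=O)c3c(C)cc(OC)cc3O)cc2O)cc1OC | target

## Step count and least certain steps

Total step count: 8. Longest linear sequence: 5 steps (1 to 3 to 5 to 6 to 12 to 13; the ring A branch 4 to 7 to 8 to 9 to 12 to 13 is equally long).

**Step 7 (key step).** The borylation could stall or lose site control, with minor attack next to the acetal oxygen. In the copper stage, protodeboronation and oxidative hydroxylation of the electron-poor arylboron species by traces of water could outrun its slow capture by the bulky carboxylate. Lewis-acid-induced loss of the acetal of 9, with cyclisation onto its own carboxyl group, is also possible. The fallback sets out from 6 and forms the same ester bond from the acyl side by known chemistry. The borylation is run as before but 10 is isolated. NaBO3·4H2O in THF/H2O at rt oxidises the C–B bond, by aryl migration from boron to oxygen, to the phenol methyl 4-[4-hydroxy-2-(methoxymethoxy)-6-methylbenzoyloxy]-2-methoxy-6-methylbenzoate F1. F1 is then acylated with 9 under DCC and DMAP, and the route is rejoined at 12.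

**Step 2.** Acyl transfer from the hindered O-acylisourea could be slow enough for rearrangement to the N-acylurea to consume 3, and a second acylation at the chelated hydroxyl could intrude. The fallback sets out from 3. 1-Chloro-N,N,2-trimethylprop-1-en-1-amine in CH2Cl2 converts it under neutral conditions to 2-(methoxymethoxy)-6-methylbenzoyl chloride F2. F2 is added to 4 with Et3N and catalytic DMAP at 0 °C, and the route is rejoined at 5.

**Step 3.** Transacylation or cleavage of the aryl ester by phenoxide or carbonate could compete with O-methylation. The fallback sets out from 4 and fixes the methyl ether before any depside exists. Benzylation with BnBr and K2CO3 in acetone gives methyl 4-(benzyloxy)-2-hydroxy-6-methylbenzoate F3. Methylation with MeI and K2CO3 in DMF gives methyl 4-(benzyloxy)-2-methoxy-6-methylbenzoate F4. Hydrogenolysis with H2 and Pd/C in EtOAc gives methyl 4-hydroxy-2-methoxy-6-methylbenzoate F5. F5 is esterified with 3 under DCC and DMAP, and the route is rejoined at 6, bypassing 5.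

**Step 6.** Saponification could remain incomplete because hydroxide reaches the shielded carbonyl poorly, and acetal loss or decarboxylation could occur on acidification. The fallback sets out from 8 and replaces acyl substitution by a redox detour. LiAlH4 in THF at 0 °C reduces the ester to [4-methoxy-2-(methoxymethoxy)-6-methylphenyl]methanol F6. MnO2 in CH2Cl2 oxidises it to 4-methoxy-2-(methoxymethoxy)-6-methylbenzaldehyde F7. Pinnick oxidation with NaClO2, NaH2PO4 and 2-methyl-2-butene in tBuOH/H2O gives the acid, and the route is rejoined at 9.

## Further compounds

F1 | step 7 | methyl 4-[4-hydroxy-2-(methoxymethoxy)-6-methylbenzoyloxy]-2-methoxy-6-methylbenzoate | COCOc1cc(O)cc(C)c1C(=O)Oc1cc(C)c(C(=O)OC)c(OC)c1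
F2 | step 2 | 2-(methoxymethoxy)-6-methylbenzoyl chloride | COCOc1cccc(C)c1C(Cl)=O
F3 | step 3 | methyl 4-(benzyloxy)-2-hydroxy-6-methylbenzoate | COC(=O)c1c(C)cc(OCc2ccccc2)cc1O
F4 | step 3 | methyl 4-(benzyloxy)-2-methoxy-6-methylbenzoate | COC(=O)c1c(C)cc(OCc2ccccc2)cc1OC
F5 | step 3 | methyl 4-hydroxy-2-methoxy-6-methylbenzoate | COC(=O)c1c(C)cc(O)cc1OC
F6 | step 6 | [4-methoxy-2-(methoxymethoxy)-6-methylphenyl]methanol | COCOc1cc(OC)cc(C)c1CO
F7 | step 6 | 4-methoxy-2-(methoxymethoxy)-6-methylbenzaldehyde | COCOc1cc(OC)cc(C)c1C=O
A1 | alternative 1 | methyl 2-diazo-4-methyl-3-oxopent-4-enoate | COC(=O)C(=[N+]=[N-])C(=O)C(C)=C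
A2 | alternative 1 | methoxyethyne (methoxyacetylene) | COC#C
A3 | alternative 1 | methyl 4-hydroxy-2-methoxy-6-methylbenzoate | COC(=O)c1c(C)cc(O)cc1OC
A4 | alternative 2 | 2,2-dimethyl-6-(2,4-dioxopentyl)-4H-1,3-dioxin-4-one | CC(=O)CC(=O)CC1=CC(=O)OC(C)(C)O1
A5 | alternative 2 | methyl 2-methoxy-6-methyl-4-(3,5,7-trioxooctanoyloxy)benzoate | COC(=O)c1c(C)cc(OC(=O)CC(=O)CC(=O)CC(C)=O)cc1OC
A6 | alternative 2 | methyl 4-(2,4-dihydroxy-6-methylbenzoyloxy)-2-methoxy-6-methylbenzoate | COC(=O)c1c(C)cc(OC(=O)c2c(C)cc(O)cc2O)cc1OC
A7 | alternative 3 | 1-(benzyloxy)-2-iodo-5-methoxy-3-methylbenzene | COc1cc(C)c(I)c(OCc2ccccc2)c1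
A8 | alternative 3 | carbon monoxide | [C-]#[O+]
A9 | alternative 3 | methyl 4-{4-[2-(benzyloxy)-4-methoxy-6-methylbenzoyloxy]-2-hydroxy-6-methylbenzoyloxy}-2-methoxy-6-methylbenzoate | COC(=O)c1c(C)cc(OC(=O)c2c(C)cc(OC(=O)c3c(C)cc(OC)cc3OCc3ccccc3)cc2O)cc1OC
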